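## Retrosynthetic overview

1. Target ⇒ open the furan O1–C2 bond: a dehydrogenative 5-endo C–O ring closure of a free 2-hydroxystilbene (a geranylated oxyresveratrol) is the last step. The furan is the only ring made; both benzene rings are bought.
2. Stilbene ⇒ Wittig C=C bond between 3-geranyl-2,4-dihydroxybenzaldehyde and a 3,5-dihydroxybenzyl phosphonium salt.
3. Aldehyde ⇒ C-geranylation of 2,4-dihydroxybenzaldehyde between its two oxygens with (E)-geranyl bromide; phosphonium salt ⇒ 3,5-dihydroxybenzyl alcohol.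
4. No protecting groups; the 2E olefin is bought and never touched.

Assumption: the target has no stereocentre, so "single enantiomer" is read as the single (2E)-geranyl isomer shown.

## Route

Step 1
Reactants: 1 2,4-dihydroxybenzaldehyde; 2 geranyl bromide [(2E)-1-bromo-3,7-dimethylocta-2,6-diene]
Product: 3 3-[(2E)-3,7-dimethylocta-2,6-dien-1-yl]-2,4-dihydroxybenzaldehyde
Conditions: KOH (10 % aq.), 0 → 23 °C
Reagents that add atoms: none
Why: Phenoxide C-alkylation in water (hydrogen bonding to the oxygens steers the ambident dianion to react at carbon), where C3 between the two oxygens is the most nucleophilic carbon and SN2 attack on the primary allylic bromide keeps the 2E geometry; no stereocentre is formed.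

Step 2
Reactants: 4 3,5-dihydroxybenzyl alcohol
Product: 5 tributyl(3,5-dihydroxybenzyl)phosphonium bromide
Conditions: n-Bu3P, HBr (48 % aq.), MeCN, 80 °C
Reagents that add atoms: tributylphosphine, CCCCP(CCCC)CCCC; hydrogen bromide, Br
Why: Phosphonium salt formation (acid-promoted substitution of the benzylic alcohol, through the benzylic bromide, by tributylphosphonium bromide made in the flask), which tolerates free phenols and gives a crystalline salt; no stereocentre is formed.

Step 3
Reactants: 3 3-[(2E)-3,7-dimethylocta-2,6-dien-1-yl]-2,4-dihydroxybenzaldehyde; 5 tributyl(3,5-dihydroxybenzyl)phosphonium bromide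
Product: 7 2-[(2E)-3,7-dimethylocta-2,6-dien-1-yl]-4-[(E)-2-(3,5-dihydroxyphenyl)ethenyl]benzene-1,3-diol, via phosphonium ylide 6 (not isolated)
Conditions: KOt-Bu (5.5 equiv), THF–DMPU, 0 → 60 °C
Reagents that add atoms: none
Why: Wittig olefination in which the strongly nucleophilic trialkylphosphonium benzylide gives the (E)-stilbene selectively, the excess base holding all four phenols as phenoxides so that none quenches the ylide; no stereocentre is formed.

Step 4
Reactants: 7 2-[(2E)-3,7-dimethylocta-2,6-dien-1-yl]-4-[(E)-2-(3,5-dihydroxyphenyl)ethenyl]benzene-1,3-diol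
Product: 8 mulberrofuran L, 5-{7-[(2E)-3,7-dimethylocta-2,6-dien-1-yl]-6-hydroxy-1-benzofuran-2-yl}benzene-1,3-diol
Conditions: 4CzIPN [1,2,3,5-tetrakis(carbazol-9-yl)-4,6-dicyanobenzene] (2 mol %), Co(dmgH)2(py)Cl (5 mol %), 2,6-lutidine (20 mol %), degassed MeCN, 450 nm LEDs, Ar, 25 °C
Reagents that add atoms: none
Why: Proposed new method: an oxidant-free, hydrogen-evolving 5-endo dehydrogenative cycloetherification of a free 2-hydroxystilbene, in which excited 4CzIPN (about +1.35 V vs SCE) can oxidise only the 2,4-dihydroxystilbene chromophore of 7 (estimated near +1.0 V) and not the isolated trisubstituted olefins (above about +1.7 V) or the meta-dihydroxyphenyl ring; the ortho-hydroxyl then adds to the benzylic carbon of the radical cation (the only alkene carbon it can reach), proton loss leaves a C3 benzylic radical, and divalent cobalt (formed from Co(dmgH)2(py)Cl by the reduced photocatalyst) removes the C2 hydrogen atom to aromatise to the benzofuran, the trivalent cobalt hydride being protonated to H2, so no stoichiometric oxidant meets the polyphenol or the geranyl chain and no stereocentre is formed; closest known reaction types: photoredox/cobaloxime acceptorless dehydrogenative alkene functionalisation and photoredox anti-Markovnikov hydroetherification of alkenols.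

## Compound list

1 | 2,4-dihydroxybenzaldehyde | O=Cc1ccc(O)cc1O | starting material
2 | geranyl bromide, (2E)-1-bromo-3,7-dimethylocta-2,6-diene | CC(C)=CCC/C(C)=C/CBr | starting material
3 | 3-[(2E)-3,7-dimethylocta-2,6-dien-1-yl]-2,4-dihydroxybenzaldehyde | CC(C)=CCC/C(C)=C/Cc1c(O)ccc(C=O)c1O | intermediate
4 | 3,5-dihydroxybenzyl alcohol | OCc1cc(O)cc(O)c1 | starting material
5 | tributyl(3,5-dihydroxybenzyl)phosphonium bromide | CCCC[P+](CCCC)(CCCC)Cc1cc(O)cc(O)c1.[Br-] | intermediate
6 | tributyl(3,5-dihydroxybenzylidene)phosphorane (ylide, present as its potassium phenoxide) | CCCCP(CCCC)(CCCC)=Cc1cc(O)cc(O)c1 | intermediate (not isolated)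
7 | 2-[(2E)-3,7-dimethylocta-2,6-dien-1-yl]-4-[(E)-2-(3,5-dihydroxyphenyl)ethenyl]benzene-1,3-diol | CC(C)=CCC/C(C)=C/Cc1c(O)ccc(/C=C/c2cc(O)cc(O)c2)c1O | intermediate
8 | mulberrofuran L, 5-{7-[(2E)-3,7-dimethylocta-2,6-dien-1-yl]-6-hydroxy-1-benzofuran-2-yl}benzene-1,3-diol | CC(C)=CCC/C(C)=C/Cc1c(O)ccc2cc(-c3cc(O)cc(O)c3)oc12 | target

## Step count and risks

Total steps: 4. Longest linear sequence: 3 (steps 1, 3, 4; or 2, 3, 4).

Steps most likely to fail:

Step 1 (C-geranylation). The yield is expected to be modest (about 20–35 %) because the 5-geranyl isomer and O-geranyl ethers form alongside. The fallback replaces phenoxide C-alkylation by directed ortho-metalation; it sets out from 2 and comes back at 3. Commercial 1,3-bis(methoxymethoxy)benzene (COCOc1cccc(OCOC)c1) is lithiated between its two acetal oxygens (n-BuLi, THF, 0 °C) to [2,6-bis(methoxymethoxy)phenyl]lithium F1. Alkylation with 2 (CuBr·SMe2, 10 mol %) gives 2-[(2E)-3,7-dimethylocta-2,6-dien-1-yl]-1,3-bis(methoxymethoxy)benzene F2. A second lithiation ortho to a MOM ether (n-BuLi, TMEDA, THF, 0 °C) gives {3-[(2E)-3,7-dimethylocta-2,6-dien-1-yl]-2,4-bis(methoxymethoxy)phenyl}lithium F3. Quenching with DMF gives 3-[(2E)-3,7-dimethylocta-2,6-dien-1-yl]-2,4-bis(methoxymethoxy)benzaldehyde F4. Cleavage of both MOM ethers (dilute HCl, MeOH, 23 °C) delivers 3.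

Step 3 (Wittig on the free dihydroxybenzaldehyde). The doubly deprotonated aldehyde is a weak electrophile and may not be consumed. The fallback reverses the polarity of the two partners; it sets out from 3 and comes back at 7. Reduction of 3 (NaBH4, MeOH, 0 °C) gives 2-[(2E)-3,7-dimethylocta-2,6-dien-1-yl]-4-(hydroxymethyl)benzene-1,3-diol F5. This ortho/para-dihydroxybenzyl alcohol ionises under weak acid and is quaternised with preformed n-Bu3P·HBr (MeCN, 23 °C) to tributyl{2,4-dihydroxy-3-[(2E)-3,7-dimethylocta-2,6-dien-1-yl]benzyl}phosphonium bromide F6. Deprotonation (KOt-Bu, THF) gives tributyl{2,4-dihydroxy-3-[(2E)-3,7-dimethylocta-2,6-dien-1-yl]benzylidene}phosphorane F7. This ylide is condensed with commercial 3,5-dihydroxybenzaldehyde (O=Cc1cc(O)cc(O)c1), whose meta-oxido groups do not deactivate the carbonyl, to give 7.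

Step 4 (the proposed new C–O ring closure). The radical cation may dimerise, or the product may be dehydrogenated further at the geranyl position next to the phenol. The fallback uses known chemistry and replaces the oxidative closure by a redox-neutral alkyne hydroalkoxylation; it sets out from 3 and comes back at 8. Seyferth–Gilbert homologation of 3 with the Ohira–Bestmann reagent (CC(=O)C(=[N+]=[N-])P(=O)(OC)OC; K2CO3, MeOH, 23 °C) gives 4-ethynyl-2-[(2E)-3,7-dimethylocta-2,6-dien-1-yl]benzene-1,3-diol F8. Sonogashira coupling with commercial 5-iodobenzene-1,3-diol (Oc1cc(O)cc(I)c1; PdCl2(PPh3)2 3 mol %, CuI 5 mol %, K2CO3, DMF, 60 °C) gives 4-[(3,5-dihydroxyphenyl)ethynyl]-2-[(2E)-3,7-dimethylocta-2,6-dien-1-yl]benzene-1,3-diol F9. In the same flask at 80 °C, F9 undergoes the well-established CuI/base-promoted 5-endo-dig cyclisation of its ortho-hydroxyl onto the alkyne to give 8.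

## Further compounds

F1 | step 1 | [2,6-bis(methoxymethoxy)phenyl]lithium | [Li]c1c(OCOC)cccc1OCOC
F2 | step 1 | 2-[(2E)-3,7-dimethylocta-2,6-dien-1-yl]-1,3-bis(methoxymethoxy)benzene | CC(C)=CCC/C(C)=C/Cc1c(OCOC)cccc1OCOC
F3 | step 1 | {3-[(2E)-3,7-dimethylocta-2,6-dien-1-yl]-2,4-bis(methoxymethoxy)phenyl}lithium | CC(C)=CCC/C(C)=C/Cc1c(OCOC)ccc([Li])c1OCOC
F4 | step 1 | 3-[(2E)-3,7-dimethylocta-2,6-dien-1-yl]-2,4-bis(methoxymethoxy)benzaldehyde | CC(C)=CCC/C(C)=C/Cc1c(OCOC)ccc(C=O)c1OCOC
F5 | step 3 | 2-[(2E)-3,7-dimethylocta-2,6-dien-1-yl]-4-(hydroxymethyl)benzene-1,3-diol | CC(C)=CCC/C(C)=C/Cc1c(O)ccc(CO)c1O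
F6 | step 3 | tributyl{2,4-dihydroxy-3-[(2E)-3,7-dimethylocta-2,6-dien-1-yl]benzyl}phosphonium bromide | CC(C)=CCC/C(C)=C/Cc1c(O)ccc(C[P+](CCCC)(CCCC)CCCC)c1O.[Br-]
F7 | step 3 | tributyl{2,4-dihydroxy-3-[(2E)-3,7-dimethylocta-2,6-dien-1-yl]benzylidene}phosphorane | CC(C)=CCC/C(C)=C/Cc1c(O)ccc(C=P(CCCC)(CCCC)CCCC)c1O
F8 | step 4 | 4-ethynyl-2-[(2E)-3,7-dimethylocta-2,6-dien-1-yl]benzene-1,3-diol | CC(C)=CCC/C(C)=C/Cc1c(O)ccc(C#C)c1O
F9 | step 4 | 4-[(3,5-dihydroxyphenyl)ethynyl]-2-[(2E)-3,7-dimethylocta-2,6-dien-1-yl]benzene-1,3-diol | CC(C)=CCC/C(C)=C/Cc1c(O)ccc(C#Cc2cc(O)cc(O)c2)c1O
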